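**Plan**
Numbering: ring A is C1(isobutyryl)–C2(=O)–C3(spiro)–C4(=O)–C5(geranyl)–C9(=O); ring B is C5–C6–C7–C8(Me2)–C1–C9; the bridge is C7–C10–C11–C3; ring E is C3–C11–C12(Me2)–C13(isopropenyl)–C14.
Retrosynthesis: a hydroxyl is put back on C10, then C7–C10 and C1–C8 are cut together, then C5–geranyl, C12–C13, C3–C11 (back to an O4 allyl ether), the two C–prenyl bonds and the C1–acyl bond.
Forward: ring A is the phloroglucinol ring; ring E is closed on it at C3 (Claisen shift, then radical 5-exo closure); after C5 geranylation one cationic step closes ring B and both seven-membered rings.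
Enabling feature: C6–C7=C8Me2 is an ordinary prenyl group on C5, and C10 can be a formyl carbon held on C11 of ring E on the C4/C5 side of spiro C3, so C7 can reach C10 and the C8 cation then lies against the C1 enol.
Stereochemistry: C3/C11 from the chair Claisen of a Z allyl ether, C13 from the radical closure (trans to the C10 arm), C5 from alkylation anti to that arm, C7 and C1 from the cage; absolute configuration by resolution of the spiro silyl ether.

Key step: step 12

Remark: the two racemic intermediates before the resolution are written as the enantiomer that is carried on, and the C10 alcohol from the key step is written as one epimer (hydroxyl on the outer face, away from ring A); either epimer would serve.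

Step 1
Reactants: 1 phloroglucinol; 2 isobutyryl chloride
Product: 3 2-methyl-1-(2,4,6-trihydroxyphenyl)propan-1-one
Conditions: AlCl3 (3 equiv), PhNO2/CH2Cl2, 0 °C to 50 °C
Reagents that add atoms: none
Why: Friedel–Crafts acylation of the electron-rich arene stops after one acyl group because the aryl ketone, chelated to aluminium, is deactivated.

Step 2
Reactants: 3 2-methyl-1-(2,4,6-trihydroxyphenyl)propan-1-one; 4 prenyl bromide
Product: 6 deoxycohumulone (the 3,5-diprenyl ketone), via monoprenyl ketone 5 (not isolated)
Conditions: 4 (2.1 equiv), 10% aq. KOH, 0 °C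
Reagents that add atoms: none
Why: C-alkylation of the phloroglucinolate in water, where hydrogen bonding to oxygen favours attack through carbon, should take place in turn at the two free ring carbons (electrophilic aromatic substitution by the allylic bromide).

Step 3
Reactants: 7 (tert-butyldimethylsilyloxy)acetaldehyde; 8 ethyl 2-[bis(2,2,2-trifluoroethoxy)phosphoryl]propanoate
Product: 9 ethyl (Z)-4-(tert-butyldimethylsilyloxy)-2-methylbut-2-enoate
Conditions: KN(SiMe3)2, 18-crown-6, THF, −78 °C
Reagents that add atoms: none
Why: Still–Gennari olefination, in which the electron-poor phosphonate under dissociating conditions eliminates from the kinetic adduct and should give the Z trisubstituted enoate.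

Step 4
Reactants: 9 ethyl (Z)-4-(tert-butyldimethylsilyloxy)-2-methylbut-2-enoate
Product: 11 (Z)-4-(tert-butyldimethylsilyloxy)-2-methylbut-2-en-1-ol, via Z-enal 10 (not isolated)
Conditions: i-Bu2AlH (2.5 equiv), CH2Cl2, −78 °C to 0 °C
Reagents that add atoms: none
Why: 1,2-reduction of the conjugated ester by the aluminium hydride passes through the aldehyde and leaves the Z double bond and the silyl ether untouched.

Step 5
Reactants: 6 deoxycohumulone; 11 (Z)-4-(tert-butyldimethylsilyloxy)-2-methylbut-2-en-1-ol
Product: 12 4-O-[(Z)-4-(tert-butyldimethylsilyloxy)-2-methylbut-2-enyl] ether of 6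
Conditions: PPh3, DIAD, THF, 0 °C to rt
Reagents that add atoms: none
Why: Mitsunobu etherification should engage only the 4-OH, the one hydroxyl that is not hydrogen-bonded to the ketone and the most acidic, and the SN2 displacement at the primary allylic carbon keeps the Z geometry.

Step 6
Reactants: 12 4-O-allyl ether of 6
Product: 13 racemic Claisen product, the enolized ring A trione whose quaternary C3 carries prenyl and the group C11H(CH2OTBS)–C12(CH3)=CH2
Conditions: PhMe, 130 °C (sealed tube)
Reagents that add atoms: none
Why: dearomatizing aromatic Claisen rearrangement to either of the two equivalent prenyl-bearing ortho carbons (the para carbon carries the acyl group, so the dienone can only tautomerize to the hydrogen-bonded enol trione), through a chair in which the C12 methyl points away from the ring and the Z CH2OTBS group is pseudo-axial, which joins C3 to C11 with the C10 arm on the side of C4, the carbon that bore the ether oxygen.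

Step 7
Reactants: 13 racemic Claisen product
Product: 14 racemic spiro silyl ether (ring E closed; CH2OTBS on C11 cis to C4 and trans to the isopropenyl group on C13)
Conditions: Co(L)Cl (5 mol%; L = N,N'-bis(3,5-di-tert-butylsalicylidene)ethylenediamine dianion), PhSiH3 (10 mol%), PhH, rt, Ar
Reagents that add atoms: none
Why: cobalt-hydride hydrogen-atom-transfer cycloisomerization of the 1,6-diene, in which the hydrogen atom goes to the CH2 of the 1,1-disubstituted alkene (the trisubstituted prenyl alkenes react far more slowly), the tertiary C12 radical closes 5-exo on C13 of the C3 prenyl group through a chair-like transition state with the CH2OTBS arm pseudo-equatorial, which sets C13 trans to that arm, and cobalt then takes a methyl hydrogen from the new tertiary radical to leave the isopropenyl group.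

Step 8
Reactants: 14 racemic spiro silyl ether
Product: 15 spiro silyl ether as the single enantiomer with the target configuration at C3, C11 and C13
Conditions: preparative SFC, amylose tris(3,5-dimethylphenylcarbamate) column, CO2/i-PrOH
Reagents that add atoms: none
Why: resolution of the racemate by chromatography on a chiral stationary phase, placed here because 14 is rigid, has a strong chromophore and precedes the costly geranyl unit; no bond is made or broken.

Step 9
Reactants: 15 resolved spiro silyl ether; 16 geranyl bromide
Product: 17 C5-geranylated spiro silyl ether (at C5 geranyl cis to C14, prenyl cis to C11)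
Conditions: NaOMe (1.5 equiv), 16 (1.5 equiv), MeOH, 0 °C to rt
Reagents that add atoms: none
Why: C-alkylation of the vinylogous enolate at C5 in a protic solvent (the alkylation that turns an acylphloroglucinol into its gem-dialkyl trione), where the CH2OTBS arm on C11 covers the face of ring A over C4–C5, so geranyl bromide should enter from the C14 face and push the prenyl group cis to the arm, which sets C5.

Step 10
Reactants: 17 C5-geranylated spiro silyl ether
Product: 18 C10 primary alcohol
Conditions: HF·pyridine, pyridine, THF, 0 °C to rt
Reagents that add atoms: none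
Why: fluoride cleavage of the primary silyl ether, after which, with C5 quaternary, the freed alcohol can at most form a reversible hemiketal with the C4 ketone.

Step 11
Reactants: 18 C10 primary alcohol
Product: 19 C10 aldehyde (spiro trione with C1 isobutyryl enol, prenyl and geranyl on C5, formyl on C11)
Conditions: (n-Pr4N)RuO4 (5 mol%), N-methylmorpholine N-oxide (2 equiv), 4 Å sieves, CH2Cl2, rt
Reagents that add atoms: none
Why: Ley–Griffith oxidation is neutral and stops at the aldehyde, the alkenes and the enolized trione are spectators, and C11, flanked by two quaternary carbons, should not epimerize.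

Step 12
Reactants: 19 C10 aldehyde
Product: 20 10-hydroxy derivative of the target (hydroxyl on the outer face of the C10–C11 bridge)
Conditions: Me2AlCl (3 equiv), CH2Cl2, −78 °C to −20 °C; then 1 M HCl
Reagents that add atoms: none
Why: Proposed new method: the first equivalent of Me2AlCl turns the C9 enol into a chelated aluminium enolate (methane is lost) and a second binds the aldehyde; C7 of the C5 prenyl alkene then adds to C10 (Prins), and the tertiary C8 cation that develops lies over the enolate and is taken by C1, so that C7–C10 and C1–C8 form in one operation. The closest known reactions are Me2AlCl-promoted intramolecular Prins and carbonyl-ene cyclizations of aldehydes onto trisubstituted alkenes and acid-mediated cation–olefin cyclizations that end on the carbon of a cyclic 1,3-dicarbonyl enol; their union in one step on such a substrate has not been shown. The Prins event is a 7-exo-trig attack on the aldehyde (ring C3–C4–C5–C6–C7–C10–C11), and the capture is a six-membered enol-endo closure onto the cation that makes ring B (C5–C6–C7–C8–C1–C9) and, with the same bond, the second seven-membered ring C1–C2–C3–C11–C10–C7–C8. C7 and C1 can only form with C8 bridging toward C1 inside the cage already fixed by C3, C5 and C11, and C10 should take its hydroxyl on the outer face because the aluminium-bound oxygen points away from ring A (this centre is removed later). The step needs prenyl to react and not geranyl or isopropenyl, and carbon capture to beat oxygen capture, proton loss and aldol addition: only the C5 substituent cis to the formyl arm reaches C10, the isopropenyl group is trans to the arm, the enolate oxygen is tied to aluminium, and C1 cannot reach C10 because the arm sits on the C4 side of the spiro centre.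

Step 13
Reactants: 20 10-hydroxy derivative of the target
Product: 21 O-(imidazol-1-ylthiocarbonyl) derivative of 20
Conditions: 1,1'-thiocarbonyldiimidazole (3 equiv), DMAP (0.2 equiv), ClCH2CH2Cl, 70 °C
Reagents that add atoms: 1,1'-thiocarbonyldiimidazole, S=C(n1ccnc1)n1ccnc1
Why: thioacylation of the secondary alcohol by acyl transfer under neutral conditions, chosen over xanthate formation so that no alkoxide is generated next to the non-enolizable tetraketone (retro-Claisen risk).

Step 14
Reactants: 21 O-(imidazol-1-ylthiocarbonyl) derivative of 20
Product: 22 CNP0280463.1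
Conditions: Bu3SnH (5 equiv), AIBN (0.2 equiv), PhMe, 100 °C
Reagents that add atoms: none
Why: Barton–McCombie deoxygenation, in which the stannyl radical adds to sulfur, the C10–O bond fragments and the secondary C10 radical is reduced by the tin hydride, kept concentrated so that hydrogen transfer outruns cyclization onto carbonyl or alkene groups; no stereocentre is touched.

**Compound list**
1 | phloroglucinol | Oc1cc(O)cc(O)c1 | starting material
2 | isobutyryl chloride | CC(C)C(Cl)=O | starting material
3 | 2-methyl-1-(2,4,6-trihydroxyphenyl)propan-1-one | CC(C)C(=O)c1c(O)cc(O)cc1O | intermediate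
4 | prenyl bromide | BrCC=C(C)C | starting material
5 | 2-methyl-1-[2,4,6-trihydroxy-3-(3-methylbut-2-enyl)phenyl]propan-1-one (monoprenyl ketone, not isolated) | CC(C)C(=O)c1c(O)cc(O)c(CC=C(C)C)c1O | intermediate
6 | deoxycohumulone, 2-methyl-1-[2,4,6-trihydroxy-3,5-bis(3-methylbut-2-enyl)phenyl]propan-1-one | CC(C)C(=O)c1c(O)c(CC=C(C)C)c(O)c(CC=C(C)C)c1O | intermediate
7 | (tert-butyldimethylsilyloxy)acetaldehyde | O=CCO[Si](C)(C)C(C)(C)C | starting material
8 | ethyl 2-[bis(2,2,2-trifluoroethoxy)phosphoryl]propanoate | CCOC(=O)C(C)P(=O)(OCC(F)(F)F)OCC(F)(F)F | starting material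
9 | ethyl (Z)-4-(tert-butyldimethylsilyloxy)-2-methylbut-2-enoate | CCOC(=O)/C(C)=C\CO[Si](C)(C)C(C)(C)C | intermediate
10 | (Z)-4-(tert-butyldimethylsilyloxy)-2-methylbut-2-enal (not isolated) | O=C/C(C)=C\CO[Si](C)(C)C(C)(C)C | intermediate
11 | (Z)-4-(tert-butyldimethylsilyloxy)-2-methylbut-2-en-1-ol | OC/C(C)=C\CO[Si](C)(C)C(C)(C)C | intermediate
12 | 4-O-[(Z)-4-(tert-butyldimethylsilyloxy)-2-methylbut-2-enyl] ether of 6 | CC(C)C(=O)c1c(O)c(CC=C(C)C)c(OC/C(C)=C\CO[Si](C)(C)C(C)(C)C)c(CC=C(C)C)c1O | intermediate
13 | racemic Claisen product: enolized ring A trione (isobutyryl on C1, prenyl on C5) whose quaternary C3 carries prenyl and C11H(CH2OTBS)–C(CH3)=CH2, C10 arm on the C4 side of C3; enantiomer carried on is drawn | CC(C)C(=O)C1=C(O)C(CC=C(C)C)=C(O)[C@](CC=C(C)C)([C@@H](CO[Si](C)(C)C(C)(C)C)C(C)=C)C1=O | intermediate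
14 | racemic spiro silyl ether: ring E spiro at C3, CH2OTBS on C11 cis to C4 and trans to isopropenyl on C13, prenyl on C5; enantiomer carried on is drawn | CC(C)C(=O)C1=C(O)C(CC=C(C)C)=C(O)[C@@]2(C[C@@H](C(C)=C)C(C)(C)[C@@H]2CO[Si](C)(C)C(C)(C)C)C1=O | intermediate
15 | resolved spiro silyl ether, the enantiomer of 14 with the target configuration at C3, C11 and C13 | CC(C)C(=O)C1=C(O)C(CC=C(C)C)=C(O)[C@@]2(C[C@@H](C(C)=C)C(C)(C)[C@@H]2CO[Si](C)(C)C(C)(C)C)C1=O | intermediate
16 | geranyl bromide | BrC/C=C(\C)CCC=C(C)C | starting material
17 | C5-geranylated spiro silyl ether (geranyl cis to C14, prenyl cis to C11) | CC(C)C(=O)C1=C(O)[C@@](CC=C(C)C)(C/C=C(\C)CCC=C(C)C)C(=O)[C@@]2(C[C@@H](C(C)=C)C(C)(C)[C@@H]2CO[Si](C)(C)C(C)(C)C)C1=O | intermediate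
18 | C10 primary alcohol | CC(C)C(=O)C1=C(O)[C@@](CC=C(C)C)(C/C=C(\C)CCC=C(C)C)C(=O)[C@@]2(C[C@@H](C(C)=C)C(C)(C)[C@@H]2CO)C1=O | intermediate
19 | C10 aldehyde, precursor of the key step | CC(C)C(=O)C1=C(O)[C@@](CC=C(C)C)(C/C=C(\C)CCC=C(C)C)C(=O)[C@@]2(C[C@@H](C(C)=C)C(C)(C)[C@@H]2C=O)C1=O | intermediate
20 | 10-hydroxy derivative of the target (hydroxyl on the outer face of the C10–C11 bridge) | C=C(C)[C@@H]1C[C@@]23C(=O)[C@@]4(C/C=C(\C)CCC=C(C)C)C[C@@H]([C@H](O)[C@H]2C1(C)C)C(C)(C)[C@](C(=O)C(C)C)(C4=O)C3=O | intermediate
21 | O-(imidazol-1-ylthiocarbonyl) derivative of 20 | C=C(C)[C@@H]1C[C@@]23C(=O)[C@@]4(C/C=C(\C)CCC=C(C)C)C[C@@H]([C@H](OC(=S)n5ccnc5)[C@H]2C1(C)C)C(C)(C)[C@](C(=O)C(C)C)(C4=O)C3=O | intermediate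
22 | CNP0280463.1 | C=C(C)[C@@H]1C[C@@]23C(=O)[C@@]4(C/C=C(\C)CCC=C(C)C)C[C@@H](C[C@H]2C1(C)C)C(C)(C)[C@](C(=O)C(C)C)(C4=O)C3=O | target

**Step count**
Total: 14 steps (12 in the main line, 2 for allylic alcohol 11). Longest linear sequence: 12 steps from phloroglucinol (steps 1, 2 and 5 to 14).

**The three steps most likely to fail**

Step 12 (key step). The C8 cation may lose a proton to the methylaluminium reagent (ene pathway) or be taken by oxygen before C1 bonds, or the alkene may add with C8 turned away from C1. The fallback separates the two bond formations into known reaction types and sets out from 19. A Lewis acid carbonyl-ene cyclization (Me2AlCl in excess, CH2Cl2, −78 °C) forms C7–C10 and leaves an isopropenyl group on C7, giving the homoallylic alcohol F1. F1 is then stirred in formic acid at room temperature, conditions under which an isopropenyl or prenyl group is protonated to the tertiary cation and alkylates the carbon of a cyclic acyl-dione enol. Protonation regenerates the C8 cation, C1 closes ring B, and the sequence comes back to the route at 20. A C7 epimer that cannot close can revert by fragmentation of the γ-hydroxy cation and add again.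

Step 7 (radical closure of ring E). The acidic enol may consume the cobalt hydride as hydrogen, the C12 radical may hand its hydrogen back faster than it cyclizes (alkene isomerization), the isopropenyl group of the product may re-enter the cycle, or facial selectivity at C13 may be poor. The fallback builds ring E by an oxidative radical annulation and sets out from 6. Treatment with Mn(OAc)3·2H2O (trivalent manganese, 2.2 equiv) and Cu(OAc)2·H2O (divalent copper, 1 equiv) in AcOH at room temperature with excess prenyl acetate should generate the C3-centred radical. This radical adds to the CH end of prenyl acetate, the tertiary radical closes 5-exo on the C3 prenyl group, and divalent copper oxidizes the resulting radical to the isopropenyl group. The product is the racemic spiro acetate F2, which must be separated from its C3/C11 diastereomer because this route has no control there. Methanolysis (K2CO3, MeOH) gives the spiro alcohol F3, which is silylated at once (TBSCl, imidazole, DMF) and comes back to the route at 14.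

Step 6 (Claisen shift). A boat transition state, or ionization and recombination of the allyl ether, may erode the C3/C11 relationship, since the Z substituent has to sit over the ring in the chair. The fallback moves the allyl group to O2 and uses the E alkene, so that the same chair carries the CH2OTBS group pseudo-equatorial and leads to the same C3/C11 relationship. It sets out from 6, with aldehyde 7 for the side chain. Wittig reaction of 7 with Ph3P=C(CH3)CHO gives the (E)-enal F4, and NaBH4 gives the (E)-alcohol F5. Compound 6 is silylated at its 4-OH (TBSCl, imidazole) to the 4-O-silyl ether F6. Mitsunobu coupling of F6 with F5 at a chelated 2-OH gives the 2-O-allyl ether F7. Heating (PhMe, 130 °C) gives the Claisen product as its C4 silyl enol ether F8. K2CO3 in MeOH at 0 °C removes the enol silyl group only and comes back to the route at 13.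

**Further compounds**
F1 | step 12 | carbonyl-ene product: seven-membered ring C3–C4–C5–C6–C7–C10–C11 closed, isopropenyl on C7, hydroxyl on C10, C1 enol intact | CC(C)C(=O)C1=C(O)[C@]2(C/C=C(\C)CCC=C(C)C)C[C@H](C(C)=C)[C@H](O)[C@H]3C(C)(C)[C@H](C(C)=C)C[C@]3(C2=O)C1=O
F2 | step 7 | racemic spiro acetate (acetate analogue of 14; enantiomer leading to the target drawn) | CC(C)C(=O)C1=C(O)C(CC=C(C)C)=C(O)[C@@]2(C[C@@H](C(C)=C)C(C)(C)[C@@H]2COC(C)=O)C1=O
F3 | step 7 | racemic spiro alcohol (desilyl analogue of 14; enantiomer leading to the target drawn) | CC(C)C(=O)C1=C(O)C(CC=C(C)C)=C(O)[C@@]2(C[C@@H](C(C)=C)C(C)(C)[C@@H]2CO)C1=O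
F4 | step 6 | (E)-4-(tert-butyldimethylsilyloxy)-2-methylbut-2-enal | O=C/C(C)=C/CO[Si](C)(C)C(C)(C)C
F5 | step 6 | (E)-4-(tert-butyldimethylsilyloxy)-2-methylbut-2-en-1-ol | OC/C(C)=C/CO[Si](C)(C)C(C)(C)C
F6 | step 6 | 4-O-tert-butyldimethylsilyl ether of 6 | CC(C)C(=O)c1c(O)c(CC=C(C)C)c(O[Si](C)(C)C(C)(C)C)c(CC=C(C)C)c1O
F7 | step 6 | 2-O-[(E)-4-(tert-butyldimethylsilyloxy)-2-methylbut-2-enyl] ether of F6 | CC(C)C(=O)c1c(O)c(CC=C(C)C)c(O[Si](C)(C)C(C)(C)C)c(CC=C(C)C)c1OC/C(C)=C/CO[Si](C)(C)C(C)(C)C
F8 | step 6 | racemic C4 tert-butyldimethylsilyl enol ether of 13 (enantiomer leading to the target drawn) | CC(C)C(=O)C1=C(O)C(CC=C(C)C)=C(O[Si](C)(C)C(C)(C)C)[C@](CC=C(C)C)([C@@H](CO[Si](C)(C)C(C)(C)C)C(C)=C)C1=O
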